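The numbers in the tables come from a simulation for an exercise.

Target comes slowly in these flasks, and the dispute is over what that slowness is made of. Substrate opens to open intermediate, the held gas dissolves as partner and turns into second intermediate, and the two intermediates join to target. Second intermediate can also leak to side product or be caught by capture agent.

| flask | substrate | capture agent | gas | temperature | remark | time |
|---|---|---|---|---|---|---|
| beta | 0.25 M | 0.017 M | 75 mM (held) | 50 °C | run made earlier |  |
| zeta | 0.25 M | 0.028 M | 75 mM (held) | 83 °C | run made earlier |  |
| epsilon | 0.38 M | 0.0125 M | 75 mM (held) | 50 °C | run made earlier |  |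
| grey | 0.25 M | 0.0125 M | 75 mM (held) | 95 °C |  | 5.0 d |
| amber | 0.25 M | 0.0125 M | 75 mM (held) | 65 °C |  | 5.0 d |
| green | 0.25 M | 0.0125 M | 75 mM (held) | 35 °C |  | 5.0 d |

| run | time / d | target / % |
|---|---|---|
| beta | 3.00 | 31.2 |
| beta | 10.0 | 88.2 |
| beta | 15.0 | 100.0 |
| beta | 25.0 | 99.2 |
| beta | 40.0 | 99.5 |
| beta | 50.0 | 100.4 |
| zeta | 0.625 | 5.5 |
| zeta | 2.08 | 17.6 |
| zeta | 3.00 | 25.6 |
| zeta | 5.00 | 39.5 |
| zeta | 8.00 | 58.7 |
| zeta | 10.0 | 69.7 |
| epsilon | 4.00 | 28.7 |
| epsilon | 12.0 | 82.3 |
| epsilon | 25.0 | 98.5 |
| epsilon | 40.0 | 99.1 |
| epsilon | 50.0 | 99.6 |

(each reading ± 0.5 percentage points)

- at the start none of partner is dissolved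
- what may be going on: substrate -> open intermediate; partner -> second intermediate; open intermediate + second intermediate -> target; second intermediate -> side product; second intermediate + capture agent -> trapped intermediate; gas <-> partner

- which flask leads in amount of target, in percent of the substrate charged ("all alike" within 1.5 percentage points) (grey / amber / green / all alike)
- how much target is there at the end, in percent of the substrate charged: grey
- how much target is there at the end, in percent of the substrate charged: amber
- how much target is there at the end, in percent of the substrate charged: green

After 3.00 d, beta at 50 °C reads a pace of 0.104 /d, the pace being the fraction of the charge turned into target per day counted from the start. Zeta at 83 °C, read at the same time, gives 0.0853 /d.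

The first chemist argues that the pace falls with heat, since zeta reads slower than beta, although zeta also holds more capture agent. On that view green, colder than the other two flasks, leads, with about 52.0% at beta's pace.

The second chemist answers that a pace counted from the start hides a lag, the induction period. Target needs opened substrate, and opening slows in the cold. Take a first-order opening and a pace that grows in step with the opened fraction, its full value held steady; integrated, this gives full pace times the time minus the opening time constant, once the time is well past that constant, so such a flask runs behind.

I side with the second. My own straight line between the two readings gives amber 0.0955 /d, hence an estimated 47.8% at the end. At beta's pace, green must therefore stay within 0.408 d of the start line to win. Beta's first reading, at 3.00 d, comes much later than that, so beta has no reading inside so short a span, and green is colder than beta. I judge a lag beyond that allowance likely in green, and so I expect amber to lead.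

The forecast took the first side, naming green with 37% for grey, 46% for amber and 51% for green, on the ground that “Cooler should still win”.

The simulation gives grey 34.1%, amber 47.2% and green 40.8%, so amber leads; the first chemist's cooling gains down to 49.7 °C, the temperature of highest target between the coldest and hottest flasks.

    substrate → open intermediate (k = 0.0210 /h, Ea = 110 kJ/mol)
    partner → second intermediate (k = 0.0880 /h, Ea = 110 kJ/mol)
    open intermediate + second intermediate → target (k = 1.40 /M/h, Ea = 62.0 kJ/mol)
    second intermediate → side product (k = 0.0350 /h, Ea = 95.0 kJ/mol)
    second intermediate + capture agent → trapped intermediate (k = 0.140 /M/h, Ea = 61.0 kJ/mol)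
    gas ⇌ partner, rate k6*(csat - [partner]) (kL = 0.0190 /h)
    (constants at 35 °C)

In green, half of the opening up to the end is done by 1.22 d, while open intermediate at 1.22 d has a half-life of 3.2 d against passing into target, longer; open intermediate holds 51.1% of the charge at 5.00 d, and green ends 1.08 d behind beta's pace, more than the 0.408 d it could afford. A flask like green kept at 50 °C ends 0.101 d behind that pace with 51.0% target, and one kept at 20 °C ends 4.35 d behind with 6.81% target and 75.6% still substrate.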